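Count turnovers.

| setting | red | eta | alpha |
|---|---|---|---|
| Q | 0.29 M | 0.43 M | 0.43 M |
| G | 0.473 M (fed, over 15 s) | 0.120 M (fed, over 15 s) | 0.473 M (fed, over 15 s) |
| temperature | 10 °C |  |  |
| remark | run made earlier; the fed solution adds 0.50 times the starting volume | at 10 °C throughout; the fed solution adds 0.50 times the starting volume | at 10 °C until 15 s, from then on at 30 °C; the fed solution adds 0.50 times the starting volume |
| time |  | 3.0 min | 3.0 min |

- red (time / s: X / %, Q / %): 10.0: 2.1, 95.1; 15.0: 4.8, 93.8; 40.0: 15.8, 80.3

(standard deviation of a reading: 1 percentage point)

* which of the two ends with the higher amount of X, in percent of the Q charged ("neither" if they lie within 2 percentage points) (eta / alpha / neither)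
* X at the end, in percent of the Q charged, eta
* X at the end, in percent of the Q charged, alpha

- charges are per starting volume, the dose included; the dosed solution carries all of it
- at the start none of Q is in solution
- what has only dissolved of Q counts as not reacted
- the earlier runs do not show what temperature does; that part of a forecast is a guess
- a reading or a percentage of X counts all its forms, free or not

After its feed, the red run loses 14 percentage points of its Q charge in 25.0 s, a reading with a scatter near 1.4 points. Q starts as a solid, so the reckoning here treats that loss as a steady stream, the same amount per second whatever the Q charge. Over 3.0 min this stream delivers 2.35 of eta's G charges. This is the turnover count: Q delivered in the time, over the charge of G.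

Take the main step first, one X per Q delivered. Eta and alpha share a Q charge, so this step of the reckoning gives both 65.6% of Q; for alpha that takes 30 °C to leave the stream unchanged, which is a guess.

Now add the G charge. Eta's count stands above one, so G is the limiting reagent and eta's X is capped at 27.9% of Q. Alpha's count is 0.596, so its G puts no cap on the stream.

Then add the rest. In the red run X gains a scattered 0.815 per Q lost, which brings the estimate for alpha to 53.5%. Eta should land under its cap, with its G thinning late. This reckoning puts alpha higher.

The forecast gives alpha, with 13% for eta (range 9% to 19%) and 65% for alpha (range 38% to 90%), on the ground that “With solid Q present, dissolved Q should stay near saturation”. Its alpha stands above the reckoning here.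

The flask gives 16.1% for eta and 36.6% for alpha, so alpha ends higher.

    Z ⇌ X, rate k1*(cs1 - [X]) while solid is left; crystals form when [X] > cs1 (solubility = 0.240 M, k = 0.190 s⁻¹)
    Q ⇌ E, rate k2*(cs2 - [E]) while solid is left; crystals form when [E] > cs2 (solubility = 0.0640 M, k = 0.0160 s⁻¹)
    E → L (k = 0.550 s⁻¹, Ea = 61.0 kJ mol⁻¹)
    2 L → D (k = 1.90 L mol⁻¹ s⁻¹, Ea = 51.0 kJ mol⁻¹)
    G + L → X (k = 2.00 L mol⁻¹ s⁻¹, Ea = 41.0 kJ mol⁻¹)
    X ⇌ J (K = 2.30, k = 0.00580 s⁻¹, Ea = 78.0 kJ mol⁻¹, ΔH = −40.0 kJ mol⁻¹)
    (constants at 10 °C)

Alpha, with a count of 0.596, has spent 56.2% of its G at 3.00 min, and holds X at 36.6% beside J at 25.3%. Eta, with a count of 2.35, keeps 2.59% of its G, and its X and J sum to 27.2% against a cap of 27.9%. The neighbouring flask is eta with 0.73 M of Q. Its count stays 2.35, and its cap drops to 16.4%. That flask keeps 2.59% of its G, and its X at 9.48% plus J at 6.53% make 16.0%.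

Readings and results were computed with constants of no real substance.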